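## Retrosynthetic overview
1. The 14-membered ring is closed last by ring-closing metathesis at C6=C7 (E), between the C8 vinyl carbinol and the allyl group on C4.
2. Before that, the 3,4-epoxide comes from a Shi epoxidation of the E-trisubstituted alkene and the 13-OAc from acetylation.
3. The cis-α-methylene-γ-butyrolactone (first ring; C1–C14 bond, C1 and C14 stereocentres) comes from an aqueous indium Barbier allylation/lactonisation of α-hydroxy aldehyde 12 with (Z)-2-(bromomethyl)enoate 21.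
4. Aldehyde 12: C8 from (R)-linalool; C12/C13 from a Sharpless epoxide opened at C3 by the linalool-derived alkyllithium (C11–C12 bond).
5. Bromide 21: carboalumination of pent-1-en-4-yne/ethylene oxide, oxidation, vinylalumination, SN2′ bromination. Ring order: lactone, then epoxide, then macrocycle.

Assumption: cembrane numbering is used for position labels (C1 = ring-fusion CH, C14 = lactone O–CH, C13 = CHOAc, C12 = CHMe, C8 = C(OH)Me, C3/C4 = epoxide); the five starting materials and all named reagents and catalysts are taken as commercial.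

## Route

Step 1
Reactants: 1 (R)-(−)-linalool [(3R)-3,7-dimethylocta-1,6-dien-3-ol]
Product: 2 triethyl{[(3R)-3,7-dimethylocta-1,6-dien-3-yl]oxy}silane
Conditions: TESOTf, 2,6-lutidine, CH2Cl2, −78 → 0 °C
Reagents that add atoms: triethylsilyl trifluoromethanesulfonate, CC[Si](CC)(CC)OS(=O)(=O)C(F)(F)F
Why: Silylation of the tertiary allylic alcohol with a silyl triflate masks the OH for the later organolithium step and blocks tetrahydrofuran formation; C8 comes unchanged from the chiral pool.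

Step 2
Reactants: 2 triethyl{[(3R)-3,7-dimethylocta-1,6-dien-3-yl]oxy}silane
Product: 4 (4R)-4-methyl-4-[(triethylsilyl)oxy]hex-5-en-1-ol, via aldehyde 3 (not isolated)
Conditions: O3, CH2Cl2/MeOH 4:1, Sudan Red 7B indicator, −78 °C; then NaBH4 (excess), −78 → 0 °C
Reagents that add atoms: ozone, [O-][O+]=O
Why: Chemoselective ozonolysis cleaves the electron-rich trisubstituted alkene much faster than the hindered vinyl group, and borohydride reduces the aldehyde in the same pot.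

Step 3
Reactants: 4 (4R)-4-methyl-4-[(triethylsilyl)oxy]hex-5-en-1-ol
Product: 5 triethyl{[(3R)-6-iodo-3-methylhex-1-en-3-yl]oxy}silane
Conditions: I2, PPh3, imidazole, CH2Cl2, 0 °C → rt
Reagents that add atoms: iodine, II
Why: Garegg–Samuelsson (Appel-type) iodination replaces the primary OH by SN2 on the alkoxyphosphonium ion; the silylated tertiary centre is inert.

Step 4
Reactants: 6 (2E)-but-2-en-1-ol
Product: 8 tert-butyldimethyl{[(2S,3S)-3-methyloxiran-2-yl]methoxy}silane, via epoxy alcohol 7 (not isolated)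
Conditions: Ti(OiPr)4 (5 mol%), L-(+)-DIPT (7 mol%), t-BuOOH (1.2 equiv), 4 Å MS, CH2Cl2, −20 °C; then TBSCl, Et3N, DMAP (cat.), −20 → 0 °C
Reagents that add atoms: tert-butyl hydroperoxide, CC(C)(C)OO; tert-butyldimethylsilyl chloride, CC(C)(C)[Si](C)(C)Cl
Why: Sharpless asymmetric epoxidation with L-(+)-tartrate gives the (2S,3S)-epoxy alcohol (future C13 and C12), which is silylated in situ because it is volatile and water-soluble.

Step 5
Reactants: 5 triethyl{[(3R)-6-iodo-3-methylhex-1-en-3-yl]oxy}silane; 8 tert-butyldimethyl{[(2S,3S)-3-methyloxiran-2-yl]methoxy}silane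
Product: 10 (2R,3S,7R)-1-[(tert-butyldimethylsilyl)oxy]-3,7-dimethyl-7-[(triethylsilyl)oxy]non-8-en-2-ol, via alkyllithium 9 (not isolated)
Conditions: 5 (1.3 equiv), t-BuLi (2.1 equiv per 5), Et2O/pentane, −78 °C; then 8, BF3·OEt2, −78 °C; aq. NaHCO3
Reagents that add atoms: none
Why: Lithium–iodine exchange at −78 °C and BF3-assisted SN2 epoxide opening occur at the methyl-bearing carbon, remote from the deactivating CH2OTBS group, with inversion, so the trans-epoxide gives the 12,13-syn array (12S,13R).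

Step 6
Reactants: 10 (2R,3S,7R)-1-[(tert-butyldimethylsilyl)oxy]-3,7-dimethyl-7-[(triethylsilyl)oxy]non-8-en-2-ol
Product: 11 (2R,3S,7R)-3,7-dimethylnon-8-ene-1,2,7-triol
Conditions: TBAF (3 equiv), THF, rt → 40 °C
Reagents that add atoms: none
Why: Fluoride-mediated global desilylation frees all three hydroxyls without touching a stereocentre.

Step 7
Reactants: 11 (2R,3S,7R)-3,7-dimethylnon-8-ene-1,2,7-triol
Product: 12 (2R,3S,7R)-2,7-dihydroxy-3,7-dimethylnon-8-enal
Conditions: TEMPO (10 mol%), PhI(OAc)2 (1.1 equiv), CH2Cl2, rt; used crude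
Reagents that add atoms: none
Why: TEMPO/PhI(OAc)2 (oxoammonium) oxidation is selective for the primary alcohol of the 1,2-diol and stops at the α-hydroxy aldehyde under non-basic conditions that do not epimerise C13.

Step 8
Reactants: 13 pent-1-en-4-yne; 14 oxirane (ethylene oxide)
Product: 16 (3E)-4-methylhepta-3,6-dien-1-ol, via alkenylalane 15 (not isolated)
Conditions: AlMe3 (2 equiv), Cp2ZrCl2 (0.25 equiv), CH2Cl2, 0 °C → rt; then n-BuLi, THF, −78 → −30 °C; then 14 (3 equiv), −30 °C → rt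
Reagents that add atoms: trimethylaluminium, C[Al](C)C
Why: Zr-catalysed Negishi carboalumination adds Me and Al syn across the alkyne only, and the derived alanate opens ethylene oxide with retention to give the E-trisubstituted homoallylic alcohol.

Step 9
Reactants: 16 (3E)-4-methylhepta-3,6-dien-1-ol
Product: 17 (3E)-4-methylhepta-3,6-dienal
Conditions: Dess–Martin periodinane, NaHCO3, CH2Cl2, 0 °C; used at once
Reagents that add atoms: none
Why: Buffered Dess–Martin oxidation gives the β,γ-unsaturated aldehyde under neutral conditions, so the skipped alkene does not move into conjugation.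

Step 10
Reactants: 17 (3E)-4-methylhepta-3,6-dienal; 18 methyl prop-2-ynoate
Product: 20 methyl (5E)-3-hydroxy-6-methyl-2-methylidenenona-5,8-dienoate (racemic), via vinylalane 19 (not isolated)
Conditions: 18, DIBAL-H, NMO, THF, 0 °C; then 17, 0 °C → rt
Reagents that add atoms: none
Why: α-Hydroalumination of the propiolate and 1,2-addition of the vinylalane (vinylalumination) gives the Morita–Baylis–Hillman-type alcohol without amine base; its carbinol centre is destroyed in the next step.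

Step 11
Reactants: 20 methyl (5E)-3-hydroxy-6-methyl-2-methylidenenona-5,8-dienoate
Product: 21 methyl (2Z,5E)-2-(bromomethyl)-6-methylnona-2,5,8-trienoate
Conditions: NBS, Me2S, CH2Cl2, 0 °C (premixed); then 20, 0 °C → rt
Reagents that add atoms: N-bromosuccinimide, O=C1CCC(=O)N1Br
Why: Corey–Kim-type activation of the allylic alcohol and SN2′ attack by bromide (allylic transposition) give the thermodynamically favoured (2Z)-2-(bromomethyl)enoate.

Step 12
Reactants: 12 (2R,3S,7R)-2,7-dihydroxy-3,7-dimethylnon-8-enal; 21 methyl (2Z,5E)-2-(bromomethyl)-6-methylnona-2,5,8-trienoate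
Product: 23 (4S,5R)-5-[(1R,2S,6R)-1,6-dihydroxy-2,6-dimethyloct-7-en-1-yl]-3-methylidene-4-[(2E)-3-methylhexa-2,5-dien-1-yl]oxolan-2-one, via hydroxy ester 22 (not isolated)
Conditions: In powder (1.5 equiv), THF/H2O 1:1, rt; then PPTS (cat.), CH2Cl2, rt
Reagents that add atoms: none
Why: In this aqueous indium Barbier allylation the free α-OH chelates indium so the allyl group adds anti to the C12 chain (13,14-syn, C14 R), the Z-allylindium reacts through a chair transition state (1,14-syn, C1 S), and the ester closes onto the C14 oxygen as the favoured five-membered cis-lactone.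

Step 13
Reactants: 23 (4S,5R)-5-[(1R,2S,6R)-1,6-dihydroxy-2,6-dimethyloct-7-en-1-yl]-3-methylidene-4-[(2E)-3-methylhexa-2,5-dien-1-yl]oxolan-2-one
Product: 24 (1R,2S,6R)-6-hydroxy-2,6-dimethyl-1-{(2R,3S)-4-methylidene-3-[(2E)-3-methylhexa-2,5-dien-1-yl]-5-oxooxolan-2-yl}oct-7-en-1-yl acetate
Conditions: Ac2O (1.5 equiv), pyridine, DMAP (cat.), CH2Cl2, 0 °C
Reagents that add atoms: acetic anhydride, CC(=O)OC(C)=O
Why: DMAP-catalysed acetylation takes the only secondary alcohol (C13-OH); the tertiary allylic C8-OH is too hindered to react.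

Step 14
Reactants: 24 (1R,2S,6R)-6-hydroxy-2,6-dimethyl-1-{(2R,3S)-4-methylidene-3-[(2E)-3-methylhexa-2,5-dien-1-yl]-5-oxooxolan-2-yl}oct-7-en-1-yl acetate
Product: 25 (1R,2S,6R)-6-hydroxy-2,6-dimethyl-1-[(2R,3S)-4-methylidene-3-{[(2R,3R)-3-methyl-3-(prop-2-en-1-yl)oxiran-2-yl]methyl}-5-oxooxolan-2-yl]oct-7-en-1-yl acetate
Conditions: Shi ketone (D-fructose-derived, 30 mol%), Oxone, K2CO3, Bu4NHSO4 (cat.), MeCN/DMM/aq. borate–EDTA buffer (pH ≈ 10.5), 0 °C
Reagents that add atoms: Oxone (potassium peroxymonosulfate), [K+].[O-]S(=O)(=O)OO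
Why: In this Shi asymmetric epoxidation the chiral dioxirane attacks only the electron-rich E-trisubstituted alkene (vinyl groups and the enoate are much slower) through a spiro transition state, giving the (3R,4R)-epoxide by reagent control.

Step 15
Reactants: 25 (1R,2S,6R)-6-hydroxy-2,6-dimethyl-1-[(2R,3S)-4-methylidene-3-{[(2R,3R)-3-methyl-3-(prop-2-en-1-yl)oxiran-2-yl]methyl}-5-oxooxolan-2-yl]oct-7-en-1-yl acetate
Product: 26 CNP0202356.3, (1S,3R,4R,6E,8R,12S,13R,14R)-13-acetoxy-3,4-epoxy-8-hydroxycembra-6,15(17)-dien-16,14-olide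
Conditions: Grubbs II (10 mol%), 1,4-benzoquinone (20 mol%), CH2Cl2 (1 mM), 40 °C
Reagents that add atoms: none
Why: Ring-closing metathesis of the two monosubstituted alkenes forms the 14-membered ring with loss of ethene; the alkene next to the quaternary carbinol forms as the E isomer, and the electron-poor methylene lactone is a spectator because the trans-epoxide rules out seven-ring closure.

## Compound list
1 | (R)-(−)-linalool, (3R)-3,7-dimethylocta-1,6-dien-3-ol | C=C[C@](C)(O)CCC=C(C)C | starting material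
2 | triethyl{[(3R)-3,7-dimethylocta-1,6-dien-3-yl]oxy}silane | C=C[C@](C)(O[Si](CC)(CC)CC)CCC=C(C)C | intermediate
3 | (4R)-4-methyl-4-[(triethylsilyl)oxy]hex-5-enal | C=C[C@](C)(O[Si](CC)(CC)CC)CCC=O | intermediate (not isolated)
4 | (4R)-4-methyl-4-[(triethylsilyl)oxy]hex-5-en-1-ol | C=C[C@](C)(O[Si](CC)(CC)CC)CCCO | intermediate
5 | triethyl{[(3R)-6-iodo-3-methylhex-1-en-3-yl]oxy}silane | C=C[C@](C)(O[Si](CC)(CC)CC)CCCI | intermediate
6 | (2E)-but-2-en-1-ol | C/C=C/CO | starting material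
7 | [(2S,3S)-3-methyloxiran-2-yl]methanol | C[C@@H]1O[C@H]1CO | intermediate (not isolated)
8 | tert-butyldimethyl{[(2S,3S)-3-methyloxiran-2-yl]methoxy}silane | C[C@@H]1O[C@H]1CO[Si](C)(C)C(C)(C)C | intermediate
9 | {(4R)-4-methyl-4-[(triethylsilyl)oxy]hex-5-en-1-yl}lithium | C=C[C@](C)(O[Si](CC)(CC)CC)CCC[Li] | intermediate (not isolated)
10 | (2R,3S,7R)-1-[(tert-butyldimethylsilyl)oxy]-3,7-dimethyl-7-[(triethylsilyl)oxy]non-8-en-2-ol | C=C[C@](C)(O[Si](CC)(CC)CC)CCC[C@H](C)[C@@H](O)CO[Si](C)(C)C(C)(C)C | intermediate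
11 | (2R,3S,7R)-3,7-dimethylnon-8-ene-1,2,7-triol | C=C[C@](C)(O)CCC[C@H](C)[C@@H](O)CO | intermediate
12 | (2R,3S,7R)-2,7-dihydroxy-3,7-dimethylnon-8-enal | C=C[C@](C)(O)CCC[C@H](C)[C@@H](O)C=O | intermediate
13 | pent-1-en-4-yne | C=CCC#C | starting material
14 | oxirane (ethylene oxide) | C1CO1 | starting material
15 | dimethyl[(1E)-2-methylpenta-1,4-dien-1-yl]alumane | C[Al](C)/C=C(\C)CC=C | intermediate (not isolated)
16 | (3E)-4-methylhepta-3,6-dien-1-ol | OCC/C=C(\C)CC=C | intermediate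
17 | (3E)-4-methylhepta-3,6-dienal | O=CC/C=C(\C)CC=C | intermediate
18 | methyl prop-2-ynoate (methyl propiolate) | C#CC(=O)OC | starting material
19 | methyl 2-[bis(2-methylpropyl)alumanyl]prop-2-enoate | C=C([Al](CC(C)C)CC(C)C)C(=O)OC | intermediate (not isolated)
20 | methyl (5E)-3-hydroxy-6-methyl-2-methylidenenona-5,8-dienoate (racemic) | C=C(C(=O)OC)C(O)C/C=C(\C)CC=C | intermediate
21 | methyl (2Z,5E)-2-(bromomethyl)-6-methylnona-2,5,8-trienoate | COC(=O)/C(CBr)=C/C/C=C(\C)CC=C | intermediate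
22 | methyl (3S,4R,5R,6S,10R)-4,5,10-trihydroxy-6,10-dimethyl-2-methylidene-3-[(2E)-3-methylhexa-2,5-dien-1-yl]dodec-11-enoate | COC(=O)C(=C)[C@H](C/C=C(\C)CC=C)[C@@H](O)[C@H](O)[C@@H](C)CCC[C@@](C)(O)C=C | intermediate (not isolated)
23 | (4S,5R)-5-[(1R,2S,6R)-1,6-dihydroxy-2,6-dimethyloct-7-en-1-yl]-3-methylidene-4-[(2E)-3-methylhexa-2,5-dien-1-yl]oxolan-2-one | C=C1C(=O)O[C@@H]([C@H](O)[C@@H](C)CCC[C@@](C)(O)C=C)[C@H]1C/C=C(\C)CC=C | intermediate
24 | (1R,2S,6R)-6-hydroxy-2,6-dimethyl-1-{(2R,3S)-4-methylidene-3-[(2E)-3-methylhexa-2,5-dien-1-yl]-5-oxooxolan-2-yl}oct-7-en-1-yl acetate | C=C1C(=O)O[C@@H]([C@H](OC(C)=O)[C@@H](C)CCC[C@@](C)(O)C=C)[C@H]1C/C=C(\C)CC=C | intermediate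
25 | (1R,2S,6R)-6-hydroxy-2,6-dimethyl-1-[(2R,3S)-4-methylidene-3-{[(2R,3R)-3-methyl-3-(prop-2-en-1-yl)oxiran-2-yl]methyl}-5-oxooxolan-2-yl]oct-7-en-1-yl acetate | C=C1C(=O)O[C@@H]([C@H](OC(C)=O)[C@@H](C)CCC[C@@](C)(O)C=C)[C@H]1C[C@H]2O[C@]2(C)CC=C | intermediate
26 | CNP0202356.3, (1S,3R,4R,6E,8R,12S,13R,14R)-13-acetoxy-3,4-epoxy-8-hydroxycembra-6,15(17)-dien-16,14-olide | C=C1C(=O)O[C@H]2[C@H](OC(C)=O)[C@@H](C)CCC[C@@](C)(O)/C=C/C[C@@]3(C)O[C@@H]3C[C@@H]12 | target

## Summary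
Total step count: 15. Longest linear sequence: 10 steps (1 → 2 → 4 → 5 → 10 → 11 → 12 → 23 → 24 → 25 → 26).

Three steps most likely to fail:

Step 5 (regioselectivity and rate of opening an internal epoxide; handling of the hexenyl-type alkyllithium). The fallback sets out from 5 and comes back at 11. The organometallic from 5 (t-BuLi, then MgBr2, CuI cat.) opens (S)-β-butyrolactone by SN2 at the methyl-bearing carbon with inversion, giving (3S,7R)-3,7-dimethyl-7-[(triethylsilyl)oxy]non-8-enoic acid F1. LiAlH4 reduction gives (3S,7R)-3,7-dimethyl-7-[(triethylsilyl)oxy]non-8-en-1-ol F2, and Dess–Martin oxidation gives (3S,7R)-3,7-dimethyl-7-[(triethylsilyl)oxy]non-8-enal F3. L-Proline-catalysed α-aminoxylation with nitrosobenzene (catalyst control, 2R) followed by NaBH4 gives (2R,3S,7R)-2-(anilinooxy)-3,7-dimethyl-7-[(triethylsilyl)oxy]non-8-en-1-ol F4. Zn/AcOH cleaves the N–O bond to (2R,3S,7R)-3,7-dimethyl-7-[(triethylsilyl)oxy]non-8-ene-1,2-diol F5, and TBAF gives 11.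

Step 12 (chelation control at C14, syn selectivity at C1, γ- versus δ-lactone, stability of the α-hydroxy aldehyde). The fallback sets out from 10 and 21 and comes back at 23; it replaces the aqueous Barbier reaction by a Lewis-acid chelation-controlled allylstannane addition. Alcohol 10 is protected with 4-methoxybenzyl trichloroacetimidate to give tert-butyl({(2R,3S,7R)-2-[(4-methoxyphenyl)methoxy]-3,7-dimethyl-7-[(triethylsilyl)oxy]non-8-en-1-yl}oxy)dimethylsilane F6. TBAF gives (2R,3S,7R)-2-[(4-methoxyphenyl)methoxy]-3,7-dimethylnon-8-ene-1,7-diol F7, and Dess–Martin oxidation gives (2R,3S,7R)-7-hydroxy-2-[(4-methoxyphenyl)methoxy]-3,7-dimethylnon-8-enal F8. Bromide 21 is converted with (Bu3Sn)2 and Pd(0) into methyl (2Z,5E)-6-methyl-2-[(tributylstannyl)methyl]nona-2,5,8-trienoate F9. MgBr2·OEt2-mediated addition of F9 to F8 (chelate between C=O and OPMB, open transition state, syn,syn) followed by PPTS lactonisation gives (4S,5R)-5-{(1R,2S,6R)-6-hydroxy-1-[(4-methoxyphenyl)methoxy]-2,6-dimethyloct-7-en-1-yl}-3-methylidene-4-[(2E)-3-methylhexa-2,5-dien-1-yl]oxolan-2-one F10. DDQ removes the PMB group to give 23.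

Step 15 (E/Z control and oligomerisation in the macrocyclic metathesis at a hindered vinyl carbinol). The fallback sets out from 11 and 21 and comes back at 26; it forms the C6=C7 alkene first and closes the ring by the Barbier reaction. Cross-metathesis of 11 with excess 21 (Hoveyda–Grubbs II) gives methyl (2Z,5E,8E,10R,14S,15R)-2-(bromomethyl)-10,15,16-trihydroxy-6,10,14-trimethylhexadeca-2,5,8-trienoate F11. TEMPO/PhI(OAc)2 gives methyl (2Z,5E,8E,10R,14S,15R)-2-(bromomethyl)-10,15-dihydroxy-6,10,14-trimethyl-16-oxohexadeca-2,5,8-trienoate F12. Intramolecular indium Barbier allylation/lactonisation at 2 mM in THF/H2O gives (1S,3E,6E,8R,12S,13R,14R)-8,13-dihydroxycembra-3,6,15(17)-trien-16,14-olide F13. Acetylation gives (1S,3E,6E,8R,12S,13R,14R)-13-acetoxy-8-hydroxycembra-3,6,15(17)-trien-16,14-olide F14, and Shi epoxidation of the trisubstituted alkene gives 26.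

## Further compounds
F1 | step 5 | (3S,7R)-3,7-dimethyl-7-[(triethylsilyl)oxy]non-8-enoic acid | C=C[C@](C)(O[Si](CC)(CC)CC)CCC[C@H](C)CC(=O)O
F2 | step 5 | (3S,7R)-3,7-dimethyl-7-[(triethylsilyl)oxy]non-8-en-1-ol | C=C[C@](C)(O[Si](CC)(CC)CC)CCC[C@H](C)CCO
F3 | step 5 | (3S,7R)-3,7-dimethyl-7-[(triethylsilyl)oxy]non-8-enal | C=C[C@](C)(O[Si](CC)(CC)CC)CCC[C@H](C)CC=O
F4 | step 5 | (2R,3S,7R)-2-(anilinooxy)-3,7-dimethyl-7-[(triethylsilyl)oxy]non-8-en-1-ol | C=C[C@](C)(O[Si](CC)(CC)CC)CCC[C@H](C)[C@@H](ONc1ccccc1)CO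
F5 | step 5 | (2R,3S,7R)-3,7-dimethyl-7-[(triethylsilyl)oxy]non-8-ene-1,2-diol | C=C[C@](C)(O[Si](CC)(CC)CC)CCC[C@H](C)[C@@H](O)CO
F6 | step 12 | tert-butyl({(2R,3S,7R)-2-[(4-methoxyphenyl)methoxy]-3,7-dimethyl-7-[(triethylsilyl)oxy]non-8-en-1-yl}oxy)dimethylsilane | C=C[C@](C)(O[Si](CC)(CC)CC)CCC[C@H](C)[C@@H](OCc1ccc(OC)cc1)CO[Si](C)(C)C(C)(C)C
F7 | step 12 | (2R,3S,7R)-2-[(4-methoxyphenyl)methoxy]-3,7-dimethylnon-8-ene-1,7-diol | C=C[C@](C)(O)CCC[C@H](C)[C@@H](OCc1ccc(OC)cc1)CO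
F8 | step 12 | (2R,3S,7R)-7-hydroxy-2-[(4-methoxyphenyl)methoxy]-3,7-dimethylnon-8-enal | C=C[C@](C)(O)CCC[C@H](C)[C@@H](OCc1ccc(OC)cc1)C=O
F9 | step 12 | methyl (2Z,5E)-6-methyl-2-[(tributylstannyl)methyl]nona-2,5,8-trienoate | COC(=O)/C(C[Sn](CCCC)(CCCC)CCCC)=C/C/C=C(\C)CC=C
F10 | step 12 | (4S,5R)-5-{(1R,2S,6R)-6-hydroxy-1-[(4-methoxyphenyl)methoxy]-2,6-dimethyloct-7-en-1-yl}-3-methylidene-4-[(2E)-3-methylhexa-2,5-dien-1-yl]oxolan-2-one | C=C1C(=O)O[C@@H]([C@H](OCc2ccc(OC)cc2)[C@@H](C)CCC[C@@](C)(O)C=C)[C@H]1C/C=C(\C)CC=C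
F11 | step 15 | methyl (2Z,5E,8E,10R,14S,15R)-2-(bromomethyl)-10,15,16-trihydroxy-6,10,14-trimethylhexadeca-2,5,8-trienoate | COC(=O)/C(CBr)=C/C/C=C(\C)C/C=C/[C@](C)(O)CCC[C@H](C)[C@@H](O)CO
F12 | step 15 | methyl (2Z,5E,8E,10R,14S,15R)-2-(bromomethyl)-10,15-dihydroxy-6,10,14-trimethyl-16-oxohexadeca-2,5,8-trienoate | COC(=O)/C(CBr)=C/C/C=C(\C)C/C=C/[C@](C)(O)CCC[C@H](C)[C@@H](O)C=O
F13 | step 15 | (1S,3E,6E,8R,12S,13R,14R)-8,13-dihydroxycembra-3,6,15(17)-trien-16,14-olide | C=C1C(=O)O[C@H]2[C@H](O)[C@@H](C)CCC[C@@](C)(O)/C=C/C/C(C)=C/C[C@@H]12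
F14 | step 15 | (1S,3E,6E,8R,12S,13R,14R)-13-acetoxy-8-hydroxycembra-3,6,15(17)-trien-16,14-olide | C=C1C(=O)O[C@H]2[C@H](OC(C)=O)[C@@H](C)CCC[C@@](C)(O)/C=C/C/C(C)=C/C[C@@H]12
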